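**Retrosynthetic overview**
- The pyran ring is closed last: C-2 of orcinol condenses with a β,β-disubstituted enal (C4–C4a, then O–C2), and a chiral Brønsted acid sets C-2 of the chromene.
- The enal comes from an isopropenyl group by cross-metathesis with crotonaldehyde; orcinol comes from m-cresol by meta C–H borylation and oxidation.
- The cyclohexane C1–C6 bond is closed by 6-exo-tet alkylation of an imide enolate. Before that, the C2–C3 bond (stereocentre to quaternary carbon) is made by enantioselective addition of a tertiary alkyl radical to an N-enoyl oxazolidinone on a chiral MgI2–bis(oxazoline) Lewis acid (key step).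
- The radical precursor is a tertiary iodide from 5-bromo-2-methylpent-2-ene and HI; the acceptor is assembled from 2-methylhexa-1,5-diene, acryloyl chloride and oxazolidin-2-one.
- Ring order: aromatic ring bought as m-cresol, then the cyclohexane (radical addition, then alkylation), then the pyran ring.

Assumption: the target SMILES is read as 2R in the chromene and 1S,2R (trans) in the cyclohexane; the sense of induction of the ligand in step 3 follows the model given there, and the antipodal ligand is used if the first run shows the opposite sense; in step 7 whichever enantiomer of the acid delivers the 2R chromene is taken, as judged from the first run.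

**Step 1**
Reactants: 1 2-methylhexa-1,5-diene; 2 acryloyl chloride (prop-2-enoyl chloride); 3 1,3-oxazolidin-2-one
Product: 5 3-[(2E)-6-methylhepta-2,6-dienoyl]-1,3-oxazolidin-2-one, via (2E)-6-methylhepta-2,6-dienoyl chloride 4 (not isolated)
Conditions: 2 (2 equiv), RuCl2(H2IMes)(=CH-C6H4-2-OiPr) (second-generation Hoveyda–Grubbs catalyst, 2 mol%), CH2Cl2, 40 °C; evaporate; then 3, n-BuLi, THF, −78 → 0 °C
Reagents that add atoms: none
Why: Olefin cross-metathesis engages only the monosubstituted alkene of 1 (the 1,1-disubstituted end is far slower toward an electron-poor partner; E-selective), and the crude acid chloride then N-acylates the lithiated oxazolidinone; no stereocentre is formed.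

**Step 2**
Reactants: 6 5-bromo-2-methylpent-2-ene
Product: 7 5-bromo-2-iodo-2-methylpentane
Conditions: HI (57% aq., 3 equiv), CH2Cl2, 0 °C, dark; used crude
Reagents that add atoms: hydrogen iodide, I
Why: Markovnikov hydroiodination through the tertiary cation, run two-phase and cold so that iodide does not exchange the primary bromide; no stereocentre is formed.

**Step 3 (key step)**
Reactants: 5 3-[(2E)-6-methylhepta-2,6-dienoyl]-1,3-oxazolidin-2-one; 7 5-bromo-2-iodo-2-methylpentane
Product: 8 3-[(3R)-3-(5-bromo-2-methylpentan-2-yl)-6-methylhept-6-enoyl]-1,3-oxazolidin-2-one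
Conditions: MgI2 (30 mol%), (3aS,3a'S,8aR,8a'R)-2,2'-(cyclopropane-1,1-diyl)bis(3a,8a-dihydro-8H-indeno[1,2-d]oxazole) (33 mol%), 4 Å MS, CH2Cl2, rt then −78 °C; 7 (4 equiv), Bu3SnH (2 equiv), Et3B (2 equiv), O2 (trace), −78 °C
Reagents that add atoms: none
Why: Chiral-Lewis-acid-catalysed enantioselective radical conjugate addition (Giese reaction of the Sibi–Porter type): Bu3Sn•/Et• abstract the tertiary iodine of 7 far faster than the primary bromine, the nucleophilic tertiary radical adds to C-3 of the s-cis imide chelated on tetrahedral divalent magnesium where the ligand blocks the Si face, so the bond to the quaternary carbon forms on the Re face and C-3 becomes R (the later ring C-2), and Bu3SnH reduces the α-radical before it can cyclise onto the isopropenyl group.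

**Step 4**
Reactants: 8 3-[(3R)-3-(5-bromo-2-methylpentan-2-yl)-6-methylhept-6-enoyl]-1,3-oxazolidin-2-one
Product: 10 (1S,2R)-3,3-dimethyl-2-(3-methylbut-3-en-1-yl)cyclohexane-1-carboxylic acid, via cyclised imide 9 (not isolated)
Conditions: NaN(SiMe3)2 (1.3 equiv), THF, −78 → 0 °C; then H2O2 (30% aq.), LiOH, THF/H2O, 0 °C; Na2SO3; HCl
Reagents that add atoms: hydrogen peroxide (as LiOOH), OO
Why: Intramolecular enolate alkylation (6-exo-tet SN2) of the Z sodium enolate closes C1–C6 through a chair transition state in which the C-2 hydrogen eclipses the enolate (allylic strain), so acyl group and side chain end up trans-diequatorial (1S set from 2R, also the thermodynamic isomer), and LiOOH then cleaves the exocyclic acyl group (Evans hydrolysis) without touching the alkene.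

**Step 5**
Reactants: 10 (1S,2R)-3,3-dimethyl-2-(3-methylbut-3-en-1-yl)cyclohexane-1-carboxylic acid; 11 (E)-but-2-enal (crotonaldehyde)
Product: 12 (1S,2R)-3,3-dimethyl-2-[(3E)-3-methyl-5-oxopent-3-en-1-yl]cyclohexane-1-carboxylic acid
Conditions: 11 (5 equiv), RuCl2(H2IMes)(=CH-C6H4-2-OiPr) (second-generation Hoveyda–Grubbs catalyst, 5 mol%), CH2Cl2, 40 °C
Reagents that add atoms: none
Why: Olefin cross-metathesis of the 1,1-disubstituted alkene with an α,β-unsaturated aldehyde (propene is lost) gives the trisubstituted enal with E favoured thermodynamically, the free acid and both ring stereocentres are untouched, and the minor Z isomer is removed by chromatography.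

**Step 6**
Reactants: 13 m-cresol (3-methylphenol)
Product: 16 orcinol (5-methylbenzene-1,3-diol), via aryl trimethylsilyl ether 14 (not isolated), via arylboronate 15 (not isolated)
Conditions: (Me3Si)2NH (0.6 equiv), neat, 100 °C, then vacuum; [Ir(OMe)(cod)]2 (1.5 mol%), 4,4'-di-tert-butyl-2,2'-bipyridine (3 mol%), HBpin (1.5 equiv), THF, 80 °C; then KHSO5 (Oxone), acetone/H2O, rt
Reagents that add atoms: potassium peroxymonosulfate (oxygen of the new OH), [K+].[O-]S(=O)(=O)OO; hexamethyldisilazane, C[Si](C)(C)N[Si](C)(C)C and pinacolborane, B1OC(C)(C)C(C)(C)O1 (their atoms stay only in 14 and 15)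
Why: One-pot O-silylation, sterically controlled iridium-catalysed C–H borylation (only C-5, meta to both substituents, is unhindered) and oxidation of the C–B bond, the silyl group being lost in the acidic aqueous oxidant; no stereocentre is formed.

**Step 7**
Reactants: 12 (1S,2R)-3,3-dimethyl-2-[(3E)-3-methyl-5-oxopent-3-en-1-yl]cyclohexane-1-carboxylic acid; 16 orcinol
Product: 18 (1S,2R)-2-{2-[(2R)-5-hydroxy-2,7-dimethyl-2H-chromen-2-yl]ethyl}-3,3-dimethylcyclohexane-1-carboxylic acid (target), via carbinol adduct 17 (not isolated)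
Conditions: 16 (1.5 equiv), 3,3'-bis(2,4,6-triisopropylphenyl)-1,1'-binaphthyl-2,2'-diyl N-triflylphosphoramide (10 mol%, enantiomer chosen for the 2R configuration of the chromene), PhMe/CH2Cl2, 5 Å MS, −30 → 0 °C
Reagents that add atoms: none
Why: Proposed new method: acid-catalysed Friedel–Crafts 1,2-addition of C-2 of orcinol (flanked by both hydroxyls) to the enal gives carbinol 17, loss of water gives the 2-hydroxyaryl allyl cation (protonated o-quinone methide) as a contact ion pair with the chiral phosphoramide anion, and C–O closure at the tertiary terminus (formally an oxa-6π electrocyclisation) sets C-2 as R under catalyst control because the remote ring centres exert no bias; the closest known reaction types are the chiral N-triflylphosphoramide ion-pair cyclisation of o-hydroxyaryl allylic alcohols to 2,2-disubstituted 2H-chromenes and the achiral amine-salt annulation of resorcinols with enals.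

**Compound list**
1 | 2-methylhexa-1,5-diene | C=C(C)CCC=C | starting material
2 | acryloyl chloride | C=CC(=O)Cl | starting material
3 | 1,3-oxazolidin-2-one | O=C1NCCO1 | starting material (released again in step 4)
4 | (2E)-6-methylhepta-2,6-dienoyl chloride | C=C(C)CC/C=C/C(=O)Cl | intermediate (not isolated)
5 | 3-[(2E)-6-methylhepta-2,6-dienoyl]-1,3-oxazolidin-2-one | C=C(C)CC/C=C/C(=O)N1CCOC1=O | intermediate
6 | 5-bromo-2-methylpent-2-ene | CC(C)=CCCBr | starting material
7 | 5-bromo-2-iodo-2-methylpentane | CC(C)(I)CCCBr | intermediate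
8 | 3-[(3R)-3-(5-bromo-2-methylpentan-2-yl)-6-methylhept-6-enoyl]-1,3-oxazolidin-2-one | C=C(C)CC[C@H](CC(=O)N1CCOC1=O)C(C)(C)CCCBr | intermediate
9 | 3-{[(1S,2R)-3,3-dimethyl-2-(3-methylbut-3-en-1-yl)cyclohexyl]carbonyl}-1,3-oxazolidin-2-one | C=C(C)CC[C@@H]1[C@@H](C(=O)N2CCOC2=O)CCCC1(C)C | intermediate (not isolated)
10 | (1S,2R)-3,3-dimethyl-2-(3-methylbut-3-en-1-yl)cyclohexane-1-carboxylic acid | C=C(C)CC[C@@H]1[C@@H](C(=O)O)CCCC1(C)C | intermediate
11 | (E)-but-2-enal (crotonaldehyde) | C/C=C/C=O | starting material
12 | (1S,2R)-3,3-dimethyl-2-[(3E)-3-methyl-5-oxopent-3-en-1-yl]cyclohexane-1-carboxylic acid | O=C/C=C(\C)CC[C@@H]1[C@@H](C(=O)O)CCCC1(C)C | intermediate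
13 | m-cresol (3-methylphenol) | Cc1cccc(O)c1 | starting material
14 | trimethyl(3-methylphenoxy)silane | Cc1cccc(O[Si](C)(C)C)c1 | intermediate (not isolated)
15 | trimethyl[3-methyl-5-(4,4,5,5-tetramethyl-1,3,2-dioxaborolan-2-yl)phenoxy]silane | Cc1cc(O[Si](C)(C)C)cc(B2OC(C)(C)C(C)(C)O2)c1 | intermediate (not isolated)
16 | orcinol (5-methylbenzene-1,3-diol) | Cc1cc(O)cc(O)c1 | intermediate
17 | (1S,2R)-2-[(3E)-5-(2,6-dihydroxy-4-methylphenyl)-5-hydroxy-3-methylpent-3-en-1-yl]-3,3-dimethylcyclohexane-1-carboxylic acid (carbinol carbon not controlled) | Cc1cc(O)c(C(O)/C=C(\C)CC[C@@H]2[C@@H](C(=O)O)CCCC2(C)C)c(O)c1 | intermediate (not isolated)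
18 | (1S,2R)-2-{2-[(2R)-5-hydroxy-2,7-dimethyl-2H-chromen-2-yl]ethyl}-3,3-dimethylcyclohexane-1-carboxylic acid | Cc1cc(O)c2c(c1)O[C@](C)(CC[C@@H]1[C@@H](C(=O)O)CCCC1(C)C)C=C2 | target

**Totals**
Total step count: 7. Longest linear sequence: 5 steps (1 → 3 → 4 → 5 → 7).

**Steps most likely to fail, with fallbacks**

Step 7 is the weakest. It is a new method, and three things can go wrong: orcinol may react at C-4 instead of C-2, the chromene may react further under acid, and catalyst control at C-2 is unproven. The fallback sets out from 12 and 16 and returns at 18. The condensation is run with ethylenediammonium diacetate (10 mol%) in toluene at 100 °C, the established amine-salt Knoevenagel/oxa-6π annulation that engages C-2 of orcinol. It gives 18 together with its C-2 epimer, (1S,2R)-2-{2-[(2S)-5-hydroxy-2,7-dimethyl-2H-chromen-2-yl]ethyl}-3,3-dimethylcyclohexane-1-carboxylic acid F1. Because the ring centres are already fixed, the two are diastereomers. They are separated by fractional crystallisation of 1-phenylethylammonium (1S,2R)-2-{2-[(2R)-5-hydroxy-2,7-dimethyl-2H-chromen-2-yl]ethyl}-3,3-dimethylcyclohexane-1-carboxylate F2 (made with the enantiomer of the amine that gives a less soluble salt with 18 than with F1), or by chromatography on a chiral phase. Acidification with HCl returns 18. F1 is re-equilibrated at C-2 by irradiation (reversible electrocyclic ring opening) and recycled.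

Step 3 is next. The tertiary radical must add to a β-alkyl acceptor with high facial control by a catalyst, and the ee may fall short; a modest shortfall can be corrected by crystallisation at the stage of acid 10. The fallback sets out from acid chloride 4 and returns at 10, replacing catalyst control by a covalently bound auxiliary. Acid chloride 4 acylates the lithium salt of (S)-4-(diphenylmethyl)oxazolidin-2-one to give (4S)-4-(diphenylmethyl)-3-[(2E)-6-methylhepta-2,6-dienoyl]-1,3-oxazolidin-2-one F3. Radical addition of 7 (Bu3SnH, Et3B/O2, Yb(OTf)3 1 equiv, CH2Cl2/THF, −78 °C) then takes place on the chelated s-cis imide anti to the diphenylmethyl group, which is again the Re face of C-3. This gives (4S)-3-[(3R)-3-(5-bromo-2-methylpentan-2-yl)-6-methylhept-6-enoyl]-4-(diphenylmethyl)-1,3-oxazolidin-2-one F4. NaN(SiMe3)2 closes the ring (auxiliary and substrate preferences are matched) to (4S)-3-{[(1S,2R)-3,3-dimethyl-2-(3-methylbut-3-en-1-yl)cyclohexyl]carbonyl}-4-(diphenylmethyl)-1,3-oxazolidin-2-one F5. LiOH/H2O2 then releases 10 and the recovered auxiliary.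

Step 5 is third. Cross-metathesis of a 1,1-disubstituted alkene with an enal can stall or give poor E/Z ratios. The fallback sets out from 10 and returns at 12. Ozonolysis (O3, CH2Cl2/MeOH, −78 °C; Me2S) gives (1S,2R)-3,3-dimethyl-2-(3-oxobutyl)cyclohexane-1-carboxylic acid F6. Peterson olefination with lithiated N-tert-butyl-2-(trimethylsilyl)ethanimine (from the imine and LiN(iPr)2, 2.2 equiv, THF, −78 → −20 °C) gives (1S,2R)-2-[(3E)-5-(tert-butylimino)-3-methylpent-3-en-1-yl]-3,3-dimethylcyclohexane-1-carboxylic acid F7. Aqueous oxalic acid hydrolyses F7 to 12.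

**Further compounds**
F1 | step 7 | (1S,2R)-2-{2-[(2S)-5-hydroxy-2,7-dimethyl-2H-chromen-2-yl]ethyl}-3,3-dimethylcyclohexane-1-carboxylic acid | Cc1cc(O)c2c(c1)O[C@@](C)(CC[C@@H]1[C@@H](C(=O)O)CCCC1(C)C)C=C2
F2 | step 7 | 1-phenylethylammonium (1S,2R)-2-{2-[(2R)-5-hydroxy-2,7-dimethyl-2H-chromen-2-yl]ethyl}-3,3-dimethylcyclohexane-1-carboxylate (one enantiomer of the cation, drawn without its configuration) | CC([NH3+])c1ccccc1.Cc1cc(O)c2c(c1)O[C@](C)(CC[C@@H]1[C@@H](C(=O)[O-])CCCC1(C)C)C=C2
F3 | step 3 | (4S)-4-(diphenylmethyl)-3-[(2E)-6-methylhepta-2,6-dienoyl]-1,3-oxazolidin-2-one | C=C(C)CC/C=C/C(=O)N1[C@@H](C(c2ccccc2)c2ccccc2)COC1=O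
F4 | step 3 | (4S)-3-[(3R)-3-(5-bromo-2-methylpentan-2-yl)-6-methylhept-6-enoyl]-4-(diphenylmethyl)-1,3-oxazolidin-2-one | C=C(C)CC[C@H](CC(=O)N1[C@@H](C(c2ccccc2)c2ccccc2)COC1=O)C(C)(C)CCCBr
F5 | step 3 | (4S)-3-{[(1S,2R)-3,3-dimethyl-2-(3-methylbut-3-en-1-yl)cyclohexyl]carbonyl}-4-(diphenylmethyl)-1,3-oxazolidin-2-one | C=C(C)CC[C@@H]1[C@@H](C(=O)N2[C@@H](C(c3ccccc3)c3ccccc3)COC2=O)CCCC1(C)C
F6 | step 5 | (1S,2R)-3,3-dimethyl-2-(3-oxobutyl)cyclohexane-1-carboxylic acid | CC(=O)CC[C@@H]1[C@@H](C(=O)O)CCCC1(C)C
F7 | step 5 | (1S,2R)-2-[(3E)-5-(tert-butylimino)-3-methylpent-3-en-1-yl]-3,3-dimethylcyclohexane-1-carboxylic acid | CC(C)(C)N=C/C=C(\C)CC[C@@H]1[C@@H](C(=O)O)CCCC1(C)C
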